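**Retrosynthetic overview**
1. Key bond: the lactone C–O bond of the 2-pyrone. The ring is unravelled to pentan-3-one (1) and bis(2,4,6-trichlorophenyl) malonate (2); forward, they pass through acyclic diketo ester 3 to pyrone 4 in one new C-acylation/lactonisation.
2. Aryl ketone half: the acyl C–C bond is cut to (R)-2-methylbutanoic acid (5) and phloroglucinol (6), joined via acid chloride 7 to ketone 8. A second C–O bond, the para aryl methyl ether, then gives 9.
3. Last-formed bond: the ArCH2–pyrone link, cut to 4, 9 and paraformaldehyde (10). Forward, methide 11 from 4 and 10 is trapped by 9 to give the target (12).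
4. Ring order: the pyrone is the only ring made (step 1) and the benzene ring is bought. The single stereocentre comes in with 5 and is carried unchanged.

Assumption: 5 is bought as the single (R)-enantiomer (the target SMILES encodes R at the acyl α-carbon) and 2 as the catalogue reagent.

**Route**

Step 1
Reactants: 1 pentan-3-one; 2 bis(2,4,6-trichlorophenyl) malonate
Product: 4 6-ethyl-4-hydroxy-5-methyl-2H-pyran-2-one, via 2,4,6-trichlorophenyl 4-methyl-3,5-dioxoheptanoate 3 (not isolated)
Conditions: 1 (3 equiv), MgBr2·OEt2 (3 equiv), i-Pr2NEt (4 equiv), CH2Cl2, 0 °C; 2 (1 equiv) added over 2 h; rt, 12 h; then 1 M HCl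
Reagents that add atoms: none
Why: Proposed new method: soft enolisation of 1 by MgBr2·OEt2/i-Pr2NEt gives a magnesium enolate that is C-acylated by the doubly activated malonate 2 (directly or through the aryloxycarbonylketene formed from 2 by E1cB loss of trichlorophenoxide), and in the magnesium-chelated diketo ester 3 the enol oxygen of the ethyl ketone then attacks the remaining aryl ester in a 6-exo-trig acyl substitution that closes the lactone C–O bond and expels the second trichlorophenoxide, the symmetric ketone leaving no regiochemical choice; the closest known reaction types are the MgBr2·OEt2/amine soft-enolisation C-acylation of ketones with activated esters, the thermal (above 200 °C) pyrone annulation of enolisable carbonyl compounds with this malonate and the base-induced lactonisation of 3,5-dioxo esters, which have not been merged into a room-temperature [3+3] pyrone annulation of a simple dialkyl ketone.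

Step 2
Reactants: 5 (R)-2-methylbutanoic acid; 6 phloroglucinol (anhydrous)
Product: 8 (R)-2-methyl-1-(2,4,6-trihydroxyphenyl)butan-1-one, via (R)-2-methylbutanoyl chloride 7 (not isolated)
Conditions: 5, (COCl)2 (1.1 equiv), DMF (cat.), CH2Cl2, 0 °C → rt; then 6, AlCl3 (3.5 equiv), PhNO2, 0 °C → rt; aq. HCl
Reagents that add atoms: none
Why: Friedel–Crafts acylation of the threefold-activated symmetric arene gives a single mono-ketone because the first acyl group deactivates the ring, and the stereocentre should be retained because the acid chloride is made without base (no ketene) and the aluminium-chelated aryl ketone, a vinylogous acid, enolises only sluggishly at or below room temperature.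

Step 3
Reactants: 8 (R)-2-methyl-1-(2,4,6-trihydroxyphenyl)butan-1-one
Product: 9 (R)-1-(2,6-dihydroxy-4-methoxyphenyl)-2-methylbutan-1-one
Conditions: Me2SO4 (1.05 equiv), K2CO3 (1.1 equiv), acetone, rt → 40 °C
Reagents that add atoms: dimethyl sulfate, COS(=O)(=O)OC
Why: Williamson-type O-methylation is selective for the 4-OH because it is the most acidic hydroxyl (para to the carbonyl) and the only one not hydrogen-bonded to or shielded by the acyl group, while the α-stereocentre is safe because the phenoxide-conjugated ketone is not enolised by carbonate.

Step 4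
Reactants: 4 6-ethyl-4-hydroxy-5-methyl-2H-pyran-2-one; 9 (R)-1-(2,6-dihydroxy-4-methoxyphenyl)-2-methylbutan-1-one; 10 paraformaldehyde
Product: 12 3-{[2,4-dihydroxy-6-methoxy-3-((2R)-2-methylbutanoyl)phenyl]methyl}-6-ethyl-4-hydroxy-5-methyl-2H-pyran-2-one (target), via 6-ethyl-5-methyl-3-methylidenepyran-2,4-dione 11 (not isolated)
Conditions: (CH2O)n (1.2 equiv), 9 (1.5 equiv), ethylenediammonium diacetate (10 mol %), CHCl3, 40 °C; 4 added over 2 h
Reagents that add atoms: none
Why: Knoevenagel condensation of the pyrone C3–H with formaldehyde gives methide 11, which is trapped in a Friedel–Crafts-type Michael addition (carba-Betti three-component coupling) by a ring carbon of 9; the two free ring positions of 9 are equivalent, so only one regioisomer can form, and no new stereocentre arises.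

**Compound list**
1 | pentan-3-one | CCC(=O)CC | starting material
2 | bis(2,4,6-trichlorophenyl) malonate | O=C(CC(=O)Oc1c(Cl)cc(Cl)cc1Cl)Oc1c(Cl)cc(Cl)cc1Cl | starting material
3 | 2,4,6-trichlorophenyl 4-methyl-3,5-dioxoheptanoate (racemic at C4, present as its magnesium enolate) | CCC(=O)C(C)C(=O)CC(=O)Oc1c(Cl)cc(Cl)cc1Cl | intermediate
4 | 6-ethyl-4-hydroxy-5-methyl-2H-pyran-2-one | CCc1oc(=O)cc(O)c1C | intermediate
5 | (R)-2-methylbutanoic acid | CC[C@@H](C)C(=O)O | starting material
6 | phloroglucinol (benzene-1,3,5-triol) | Oc1cc(O)cc(O)c1 | starting material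
7 | (R)-2-methylbutanoyl chloride | CC[C@@H](C)C(Cl)=O | intermediate
8 | (R)-2-methyl-1-(2,4,6-trihydroxyphenyl)butan-1-one | CC[C@@H](C)C(=O)c1c(O)cc(O)cc1O | intermediate
9 | (R)-1-(2,6-dihydroxy-4-methoxyphenyl)-2-methylbutan-1-one | CC[C@@H](C)C(=O)c1c(O)cc(OC)cc1O | intermediate
10 | paraformaldehyde (reacts as formaldehyde) | C=O | starting material
11 | 6-ethyl-5-methyl-3-methylidene-2H-pyran-2,4(3H)-dione | CCC1=C(C)C(=O)C(=C)C(=O)O1 | intermediate
12 | 3-{[2,4-dihydroxy-6-methoxy-3-((2R)-2-methylbutanoyl)phenyl]methyl}-6-ethyl-4-hydroxy-5-methyl-2H-pyran-2-one | CCc1oc(=O)c(Cc2c(OC)cc(O)c(C(=O)[C@H](C)CC)c2O)c(O)c1C | target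

**Summary**
Total step count: 4 (convergent).
Longest linear sequence: 3 steps (5 and 6 → 8 → 9 → 12); the pyrone branch is 1 step.

Steps most likely to fail:

- **Step 1 (proposed new annulation).** The more acidic malonate may be enolised in place of the ketone, the triketide may close by Claisen instead of lactonisation, or 4 may be acylated again. The fallback sets out from 1 and comes back at 4. 1 is silylated (Me3SiCl, NaI, Et3N, MeCN, rt) to (Z)-trimethyl(pent-2-en-3-yloxy)silane F1. F1 is then treated with malonyl dichloride in Et2O from −78 °C to rt. This is the known silyl enol ether/malonyl dichloride pyrone synthesis: C-acylation, then O-acylative ring closure with loss of Me3SiCl and HCl, giving 4.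

- **Step 4 (three-component coupling).** Methide 11 may be captured by a second molecule of 4 to give the methylene-bis-pyrone, or 12 may be alkylated again at its remaining ring position. The fallback sets out from 4 and comes back at 12. 4 is aminomethylated with dimethylmethylideneammonium iodide in CH2Cl2 at rt to the Mannich base 3-[(dimethylamino)methyl]-6-ethyl-4-hydroxy-5-methyl-2H-pyran-2-one F3, which is isolated free of 4. F3 is then heated with 9 (1.5 equiv) in 1,4-dioxane at 90 °C. Thermal loss of dimethylamine regenerates 11 with no free pyrone present to compete, and 9 adds to give 12.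

- **Step 3 (mono-O-methylation).** Over-methylation to the 2,4-dimethyl ether or incomplete conversion may make the separation poor. The fallback sets out from 8 and comes back at 9. 8 is exhaustively methylated (Me2SO4 in excess, K2CO3, acetone, reflux) to (R)-2-methyl-1-(2,4,6-trimethoxyphenyl)butan-1-one F2. BBr3 (2.2 equiv, CH2Cl2, −78 → 0 °C) then cleaves only the two methyl ethers ortho to the carbonyl group by chelation-directed demethylation, leaving the para methyl ether and giving 9.

**Further compounds**
F1 | step 1 | (Z)-trimethyl(pent-2-en-3-yloxy)silane | C/C=C(\O[Si](C)(C)C)CC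
F2 | step 3 | (R)-2-methyl-1-(2,4,6-trimethoxyphenyl)butan-1-one | CC[C@@H](C)C(=O)c1c(OC)cc(OC)cc1OC
F3 | step 4 | 3-[(dimethylamino)methyl]-6-ethyl-4-hydroxy-5-methyl-2H-pyran-2-one | CCc1oc(=O)c(CN(C)C)c(O)c1C
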